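The constants below set one number for this flask: how much nucleophile brings the electrophile, the limiting reagent, to the asked part within the run.

    acid set free + target → side product (k1 = 3.5 × 10⁻⁵ /M/s)
    nucleophile + acid set free ⇌ protonated nucleophile, settled at all times (K2 = 690 /M)
    electrophile + nucleophile → acid set free + target (k3 = 2.9 × 10⁻⁵ /M/s)
    nucleophile + protic impurity → quenched reagent (k4 = 0.0052 /M/s)

electrophile 0.25 M; protic impurity 5.00 mM; time 2.5 d

- the concentration of nucleophile at which the part of the electrophile that has reacted at 2.5 d is just 90 %, in M

The flask's clock, the rate constant of the target step times the electrophile charge times the run time, reads 1.57. Counted in electrophile charges, the usable nucleophile is the amount charged less the impurity's 2.00 % of a charge, which goes first, its constant being far larger than that of the target step. Per unit of clock, the starting rate equals that usable amount. Two factors slow it. The electrophile's factor falls to 10.0 % of its start at the end. The nucleophile's factor falls at two nucleophile per electrophile reacted, because at a free nucleophile of one electrophile charge, about where this reckoning ends, the balance holds acid as protonated nucleophile by 172 to one. Summed over the run, the spare (usable charges beyond 2) times the clock equals the ln of the nucleophile's end factor over the electrophile's. A trial of 3 usable charges gives that ln as 1.39. Frozen there, it gives 2.89 charges; the ln then moves to 1.32, which gives 2.85. With the impurity added back, this reckoning stops at 0.716 M.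

The forecast is lower than that: 0.709 M, within 0.7 M to 0.72 M, on the ground that “Each electrophile consumed effectively uses two nucleophiles”.

The simulation gives 0.709 M, which is 2.84 over the electrophile charged. At 0.416 d in this flask the electrophile's half-life by the target step is 0.58 d, far shorter than the target's 680 d by the step to side product. A flask with a quarter more nucleophile holds 3.53 usable charges; on the same clock the end factors stand 10.9 to one, which puts the part reacted at 95.8 %, and the simulation of that flask gives 95.8 %.

All constants were set for the occasion; no experiment stands behind them.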